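The dispiro cyclobutane is the anemonin-type head-to-head [2+2] dimer of a 4-bromo-5-(bromomethylidene)furan-2(5H)-one, so both lactone rings are made at the monomer stage. In each ring (O1, C2, C3, C4, C5) the O1-bridged pair C2/C5 maps onto C5/C2 of a 2-(dibromomethyl)-5-ethoxyoxazole and C3=C4(Br) onto a bromoynone. One Diels–Alder/retro-Diels–Alder cascade joins C2–C3 and C4–C5, expels acetonitrile and gives a 2-ethoxy-5-(dibromomethyl)furan, which collapses to the bromomethylidene butenolide. CBS reduction, photodimerisation and a desymmetrising mono-inversion of the twofold-symmetric diol then set the (S)- and (R)-acetoxybutyl chains.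

Key step: step 5

Remark on the chemistry: the two lactone rings are interchanged by the twofold axis of the core, so the target is fully defined as the (5S,6S,11R,12R) core carrying one (1S)- and one (1R)-1-acetoxybutyl chain. Step 8 is expected to give, beside 12, its diastereomer with the mirror-image (5R,6R,11S,12S) core (CCC[C@@H](O)C1=C(Br)[C@]2(OC1=O)[C@H](Br)[C@@H](Br)[C@]21OC(=O)C([C@@H](CCC)O)=C1Br); it is assumed separable on silica and is discarded.

Step 1
Reactants: 1 L-alanine ethyl ester hydrochloride; 2 dibromoacetic acid
Product: 3 ethyl N-(2,2-dibromoacetyl)-L-alaninate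
Conditions: EDC·HCl, iPr2NEt, CH2Cl2, 0 → 23 °C
Reagents that add atoms: none
Why: Carbodiimide amide coupling of the amine freed by iPr2NEt with the activated acid; the alanine stereocentre is irrelevant because it becomes sp2 C4 of the oxazole in step 2.

Step 2
Reactants: 3 ethyl N-(2,2-dibromoacetyl)-L-alaninate
Product: 4 2-(dibromomethyl)-5-ethoxy-4-methyl-1,3-oxazole
Conditions: P2O5, CHCl3, reflux
Reagents that add atoms: none
Why: Robinson–Gabriel-type cyclodehydration of an N-acyl α-amino ester, the standard entry to 5-alkoxyoxazoles, in which the amide oxygen closes onto the activated ester carbonyl and loss of water aromatises the ring.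

Step 3
Reactants: 5 hex-1-yn-3-ol (racemic)
Product: 6 1-bromohex-1-yn-3-ol (racemic)
Conditions: NBS, AgNO3 (10 mol %), acetone, 23 °C, dark
Reagents that add atoms: N-bromosuccinimide, O=C1CCC(=O)N1Br
Why: Silver-catalysed electrophilic bromination of the terminal alkyne C–H through the silver acetylide, which leaves the secondary alcohol untouched.

Step 4
Reactants: 6 1-bromohex-1-yn-3-ol
Product: 7 1-bromohex-1-yn-3-one
Conditions: Dess–Martin periodinane, CH2Cl2, 0 → 23 °C
Reagents that add atoms: none
Why: Dess–Martin oxidation of the propargylic alcohol under neutral conditions that spare the bromoalkyne; the carbinol centre is erased on purpose because the ketone is needed to activate the dienophile and is reset in step 7.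

Step 5
Reactants: 4 2-(dibromomethyl)-5-ethoxy-4-methyl-1,3-oxazole; 7 1-bromohex-1-yn-3-one
Product: 9 1-[4-bromo-5-(dibromomethyl)-2-ethoxyfuran-3-yl]butan-1-one, via bicyclic Diels–Alder adduct 8 (not isolated)
Conditions: PhMe (1 M), 80 °C, sealed tube, dark
Reagents that add atoms: none
Why: The 2-azadiene of 4 (C5=C4–N3=C2, raised in energy by the 5-ethoxy group) adds across the electron-poor triple bond of 7 in a normal-demand [4+2] cycloaddition, joining oxazole C5 to the acyl-bearing alkyne carbon and oxazole C2 to the bromine-bearing alkyne carbon; these are the C2–C3 and C4–C5 bonds of each lactone ring of 14, and adduct 8 then loses acetonitrile by retro-[4+2] to give the furan. This is the classical oxazole–alkyne Diels–Alder/retro-Diels–Alder furan synthesis, known for 5-alkoxyoxazoles with acetylenic esters and ketones. The only ring closed is the six-membered ring of the 7-oxa-2-azabicyclo[2.2.1]heptadiene 8 (concerted suprafacial [4+2]); the five-membered ring that survives is the oxazole O1/C2/C5 unit plus the two alkyne carbons. The two bridgehead stereocentres of 8 are transient and vanish on cycloreversion, so no stereocontrol is needed. The step needs regioselectivity: the 5-ethoxy donor places the largest HOMO coefficient on oxazole C2, which pairs with the β-carbon (C–Br) of the ynone, so the ethoxy-bearing carbon ends next to the acyl-bearing carbon, the orientation known for 5-alkoxyoxazoles with acrylic and propiolic dienophiles. It also needs cycloaddition to outrun conjugate or halophilic attack on the bromoynone, which a concentrated, base-free, non-polar medium favours.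

Step 6
Reactants: 9 1-[4-bromo-5-(dibromomethyl)-2-ethoxyfuran-3-yl]butan-1-one
Product: 10 (5Z)-4-bromo-5-(bromomethylidene)-3-butanoylfuran-2(5H)-one
Conditions: ZnBr2 (20 mol %), CH2Cl2, 0 → 23 °C, anhydrous; filtration through silica
Reagents that add atoms: none
Why: ZnBr2 assists ionisation of one C–Br bond of the dibromomethyl group with push from the 2-ethoxy oxygen through the furan, and bromide then dealkylates the resulting O-ethyl lactonium ion (Pinner-type collapse, as when 2-alkoxyfurans serve as butenolide synthons), giving the bromomethylidene butenolide with the exocyclic bromine away from C4–Br; the double-bond geometry is not critical because step 8 equilibrates it.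

Step 7
Reactants: 10 (5Z)-4-bromo-5-(bromomethylidene)-3-butanoylfuran-2(5H)-one
Product: 11 (5Z)-4-bromo-5-(bromomethylidene)-3-[(1R)-1-hydroxybutyl]furan-2(5H)-one
Conditions: (S)-2-methyl-CBS-oxazaborolidine (20 mol %), catecholborane, PhMe, −78 °C; MeOH, then aqueous work-up
Reagents that add atoms: none
Why: Corey–Bakshi–Shibata reduction in which the tetrasubstituted alkenyl group is the large and n-propyl the small ketone substituent, so the (S)-catalyst should give the (1R)-carbinol, and the boron-activated 1,2-pathway at low temperature avoids conjugate attack at C4–Br.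

Step 8
Reactants: 11 (5Z)-4-bromo-5-(bromomethylidene)-3-[(1R)-1-hydroxybutyl]furan-2(5H)-one (two molecules)
Product: 12 (5S,6S,11R,12R)-4,10,11,12-tetrabromo-3,9-bis[(1R)-1-hydroxybutyl]-1,7-dioxadispiro[4.0.4.2]dodeca-3,9-diene-2,8-dione
Conditions: hν (405 nm), thioxanthen-9-one (10 mol %), degassed CH2Cl2 (0.5 M), 0 °C, stopped at partial conversion; silica gel chromatography
Reagents that add atoms: none
Why: Triplet-sensitised head-to-head [2+2] photodimerisation across the exocyclic C5=CHBr bonds (the reaction that turns protoanemonin into anemonin): bonding of the two CHBr carbons gives the bis(oxypentadienyl) 1,4-diradical, which should close with the ring oxygens anti, the bromines trans and each bromine cis to C4 of its neighbouring lactone, setting the four ring stereocentres relative to one another, while the remote (1R)-carbinols cannot bias the absolute sense, so the (5S,6S,11R,12R) diastereomer is taken by chromatography.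

Step 9
Reactants: 12 the (5S,6S,11R,12R) bis[(1R)-hydroxybutyl] dimer
Product: 13 (1R)-1-[(5S,6S,11R,12R)-4,10,11,12-tetrabromo-9-[(1R)-1-hydroxybutyl]-2,8-dioxo-1,7-dioxadispiro[4.0.4.2]dodeca-3,9-dien-3-yl]butyl acetate
Conditions: Ac2O (1.0 equiv), pyridine, CH2Cl2, 0 °C; recovered 12 recycled
Reagents that add atoms: acetic anhydride, CC(=O)OC(C)=O
Why: Acylation with one equivalent of anhydride, in which the two hydroxyl groups are homotopic through the twofold axis, so mono-acylation can give only one mono-acetate, with retention at the carbinol.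

Step 10
Reactants: 13 the mono-acetate with one free (1R)-alcohol
Product: 14 target CNP0266230.1, (5S,6S,11R,12R)-3-[(1S)-1-acetoxybutyl]-9-[(1R)-1-acetoxybutyl]-4,10,11,12-tetrabromo-1,7-dioxadispiro[4.0.4.2]dodeca-3,9-diene-2,8-dione
Conditions: PPh3 and DIAD premixed at 0 °C, then AcOH and 13, PhMe/THF, 0 → 23 °C
Reagents that add atoms: acetic acid, CC(=O)O
Why: Mitsunobu esterification in which the preformed phosphine–azodicarboxylate betaine activates the remaining (1R)-alcohol as its alkoxyphosphonium ion and acetate displaces it by SN2 with inversion to the (1S)-acetate, SN2′ attack being blocked by the fully substituted, bromine-bearing C4.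

Compound list
1 | L-alanine ethyl ester hydrochloride | C[C@H](N)C(=O)OCC.Cl | starting material
2 | dibromoacetic acid | OC(=O)C(Br)Br | starting material
3 | ethyl N-(2,2-dibromoacetyl)-L-alaninate | C[C@H](NC(=O)C(Br)Br)C(=O)OCC | intermediate
4 | 2-(dibromomethyl)-5-ethoxy-4-methyl-1,3-oxazole | CCOc1oc(C(Br)Br)nc1C | intermediate
5 | hex-1-yn-3-ol (racemic) | CCCC(O)C#C | starting material
6 | 1-bromohex-1-yn-3-ol (racemic) | CCCC(O)C#CBr | intermediate
7 | 1-bromohex-1-yn-3-one | CCCC(=O)C#CBr | intermediate
8 | 1-[6-bromo-1-(dibromomethyl)-4-ethoxy-3-methyl-7-oxa-2-azabicyclo[2.2.1]hepta-2,5-dien-5-yl]butan-1-one (racemic, transient, not isolated) | CCOC12OC(C(Br)Br)(N=C1C)C(Br)=C2C(=O)CCC | intermediate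
9 | 1-[4-bromo-5-(dibromomethyl)-2-ethoxyfuran-3-yl]butan-1-one | CCOc1oc(C(Br)Br)c(Br)c1C(=O)CCC | intermediate
10 | (5Z)-4-bromo-5-(bromomethylidene)-3-butanoylfuran-2(5H)-one | CCCC(=O)C1=C(Br)/C(=C/Br)OC1=O | intermediate
11 | (5Z)-4-bromo-5-(bromomethylidene)-3-[(1R)-1-hydroxybutyl]furan-2(5H)-one | CCC[C@@H](O)C1=C(Br)/C(=C/Br)OC1=O | intermediate
12 | (5S,6S,11R,12R)-4,10,11,12-tetrabromo-3,9-bis[(1R)-1-hydroxybutyl]-1,7-dioxadispiro[4.0.4.2]dodeca-3,9-diene-2,8-dione | CCC[C@@H](O)C1=C(Br)[C@@]2(OC1=O)[C@@H](Br)[C@H](Br)[C@@]21OC(=O)C([C@@H](CCC)O)=C1Br | intermediate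
13 | (1R)-1-[(5S,6S,11R,12R)-4,10,11,12-tetrabromo-9-[(1R)-1-hydroxybutyl]-2,8-dioxo-1,7-dioxadispiro[4.0.4.2]dodeca-3,9-dien-3-yl]butyl acetate | CCC[C@@H](O)C1=C(Br)[C@@]2(OC1=O)[C@@H](Br)[C@H](Br)[C@@]21OC(=O)C([C@@H](CCC)OC(C)=O)=C1Br | intermediate
14 | CNP0266230.1, (5S,6S,11R,12R)-3-[(1S)-1-acetoxybutyl]-9-[(1R)-1-acetoxybutyl]-4,10,11,12-tetrabromo-1,7-dioxadispiro[4.0.4.2]dodeca-3,9-diene-2,8-dione | CCC[C@H](OC(C)=O)C1=C(Br)[C@@]2(OC1=O)[C@@H](Br)[C@H](Br)[C@@]21OC(=O)C([C@@H](CCC)OC(C)=O)=C1Br | target

Total step count: 10. Longest linear sequence: 8 steps (1, 2, 5, 6, 7, 8, 9, 10; the branch 3, 4 joins at step 5).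

Steps most likely to fail

Step 5. The bromoynone may be consumed by conjugate or halophilic attack and oligomerisation faster than it adds to the diene, which the dibromomethyl group deactivates inductively, and regioselectivity may erode. Fallback, setting out from 7 and coming back at 9: the exocyclic carbon is no longer carried through the cycloaddition. Compound 7 is heated in toluene with commercial, more electron-rich 5-ethoxy-4-methyl-1,3-oxazole to give, after loss of acetonitrile, 1-(4-bromo-2-ethoxyfuran-3-yl)butan-1-one F1. Vilsmeier–Haack formylation (POCl3, DMF, then aqueous NaOAc) at the only free, ethoxy-activated ring position gives 3-bromo-4-butanoyl-5-ethoxyfuran-2-carbaldehyde F2. Deoxygenative gem-dibromination of the aldehyde with triphenyl phosphite and Br2 in CH2Cl2 at −78 °C, conditions under which the ketone should not react, gives 9.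

Step 8. Ring closure of the 1,4-diradical may be unselective at the CHBr carbons or leak to head-to-tail products, and C–Br homolysis may compete under irradiation of the hydroxy monomer; the absolute sense of the core is in any case not biased. Fallback, setting out from 10 and coming back at 12: the dimerisation is moved to the achiral ketone. Its acyl-extended chromophore should allow direct excitation with visible light without a sensitiser, and it can give only one racemic twofold-symmetric head-to-head dimer, rac-(5S,6S,11R,12R)-4,10,11,12-tetrabromo-3,9-dibutanoyl-1,7-dioxadispiro[4.0.4.2]dodeca-3,9-diene-2,8-dione F3. Both ketones of F3 are then reduced with (S)-2-methyl-CBS-oxazaborolidine and catecholborane; the two enantiomers of F3 give 12 and its core diastereomer, which are separated as in the main route.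

Step 10. Free phosphine may attack the vicinal dibromide or the β-bromobutenolide (debromination, addition–elimination), or SN2′ substitution and elimination may replace clean inversion at the hindered carbinol. Fallback, setting out from 13 and coming back at 14: inversion by oxidation and reduction. Dess–Martin oxidation of the free alcohol gives (1R)-1-[(5S,6S,11R,12R)-4,10,11,12-tetrabromo-9-butanoyl-2,8-dioxo-1,7-dioxadispiro[4.0.4.2]dodeca-3,9-dien-3-yl]butyl acetate F4. Reduction with (R)-2-methyl-CBS-oxazaborolidine and catecholborane gives the (1S)-alcohol, (1R)-1-[(5S,6S,11R,12R)-4,10,11,12-tetrabromo-9-[(1S)-1-hydroxybutyl]-2,8-dioxo-1,7-dioxadispiro[4.0.4.2]dodeca-3,9-dien-3-yl]butyl acetate F5. Acetylation (Ac2O, pyridine) gives 14.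

Further compounds
F1 | step 5 | 1-(4-bromo-2-ethoxyfuran-3-yl)butan-1-one | CCOc1occ(Br)c1C(=O)CCC
F2 | step 5 | 3-bromo-4-butanoyl-5-ethoxyfuran-2-carbaldehyde | CCOc1oc(C=O)c(Br)c1C(=O)CCC
F3 | step 8 | rac-(5S,6S,11R,12R)-4,10,11,12-tetrabromo-3,9-dibutanoyl-1,7-dioxadispiro[4.0.4.2]dodeca-3,9-diene-2,8-dione (racemate, one enantiomer drawn) | CCCC(=O)C1=C(Br)[C@@]2(OC1=O)[C@@H](Br)[C@H](Br)[C@@]21OC(=O)C(C(=O)CCC)=C1Br
F4 | step 10 | (1R)-1-[(5S,6S,11R,12R)-4,10,11,12-tetrabromo-9-butanoyl-2,8-dioxo-1,7-dioxadispiro[4.0.4.2]dodeca-3,9-dien-3-yl]butyl acetate | CCCC(=O)C1=C(Br)[C@@]2(OC1=O)[C@@H](Br)[C@H](Br)[C@@]21OC(=O)C([C@@H](CCC)OC(C)=O)=C1Br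
F5 | step 10 | (1R)-1-[(5S,6S,11R,12R)-4,10,11,12-tetrabromo-9-[(1S)-1-hydroxybutyl]-2,8-dioxo-1,7-dioxadispiro[4.0.4.2]dodeca-3,9-dien-3-yl]butyl acetate | CCC[C@H](O)C1=C(Br)[C@@]2(OC1=O)[C@@H](Br)[C@H](Br)[C@@]21OC(=O)C([C@@H](CCC)OC(C)=O)=C1Br
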